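## Remarks on the chemistry

- **Structure check.** In the target string C2 carries O1, phenyl, C3 and H in the sense that corresponds to S, and natural (S)-pinostrobin has the same sense, so the stereocentre can be bought. The bromine of 5-bromo-2-hydroxybenzyl alcohol sits para to the phenol oxygen, which is where each distal CH2 of the target is attached (C5''). No constitutional or configurational correction is needed.
- **Design change.** The terminal phenols are carried as methoxymethyl (MOM) ethers, where benzyl ethers would be the more obvious choice. With acetates on the flavanone half and MOM on the zinc half, one acid-catalysed methanolysis frees all five phenols. This saves a step and avoids hydrogenation over palladium of a substrate with a benzylic C2–O1 bond and an aryl ketone. The disconnection is unchanged; the benzyl variant is kept as a reserve.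
- **Assumption.** (S)-Pinostrobin is bought as the enantiopure natural product and its enantiomeric purity is checked before use.

## Structural features

The target is a (2S)-flavanone: benzene ring A is fused to the dihydropyranone ring C, which carries phenyl ring B at C2 and the ketone at C4. Ring A is hexasubstituted, with a hydroxyl at C5 hydrogen-bonded to the C4 carbonyl, a methoxy group at C7 and two identical benzylic arms at C6 and C8. Each arm is a 2-hydroxybenzyl unit (middle ring) that carries, at C5'' para to its own hydroxyl, a second 2-hydroxybenzyl unit (terminal ring), so the molecule has four diarylmethane CH2 links, five phenols and seven rings. C2 is the only stereocentre and has no stereogenic neighbour, so the task is to keep it, not to relate it to anything. It is also the fragile point: base, and more slowly hot acid, open ring C by retro-oxa-Michael reaction to the achiral 2'-hydroxychalcone, and the C2–O1 bond is benzylic and open to hydrogenolysis; the free polyphenol is also oxidation-sensitive in basic media. The real difficulty is regiochemical: four aryl–CH2 bonds must be placed around an electron-rich, crowded core, each distal CH2 para to a middle-ring oxygen and ortho to a terminal-ring oxygen, under conditions mild enough for C2. The key step uses the fact that C5'' of each middle ring is para to the arm oxygen and can carry bromine from the start, so both C5''–CH2 bonds are made by cross-coupling at predetermined carbons, while C6 and C8, the only free positions of ring A, take the arms.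

## Logic of the disconnections

**12 to 11.** No skeletal bond is cut. The five phenols are traced back to three acetate esters (ring A and the two middle rings) and two methoxymethyl acetals (terminal rings). Both kinds of group fall to acid-catalysed alcoholysis, so one operation suffices and neither base nor hydrogen over a metal touches the flavanone. The forward step demands acid mild enough to leave ring C closed.

**11 to 5 and 10.** The two C5''–CH2 bonds are cut, each between an sp2 carbon of a middle ring and the benzylic carbon of a terminal unit. These bonds lie far from the stereocentre and from the crowded ring A, are the same on both arms, and have an sp2 partner that can carry a halogen from a commercial building block. The cut removes both terminal rings at once and leaves a dibromide and one small organometallic. The forward step must add twice, must select C–Br over a ketone, three esters and two acetals, and must run without base.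

**5 to 4.** Three O–acetyl bonds are cut. The acetates remove every acidic proton before the organozinc is introduced and are cleaved later together with the acetals. The forward acylation must reach the hydrogen-bonded C5 hydroxyl without base-induced opening of ring C.

**4 to 1 and 2.** The C6–CH2 and C8–CH2 bonds are cut. Ring A of 1 has exactly two unsubstituted carbons, both activated by three oxygen substituents, and 2 is a latent benzylic electrophile (through 3) that already holds bromine para to its oxygen. This takes the flavanone half back to two commercial compounds and lets the stereocentre be bought. The forward step must alkylate both positions fully, must not alkylate the arm phenols further, and must not racemise C2.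

**10 to 9, 7 and 6.** The C–Zn bond is traced to a C–Cl bond (9), this to the benzylic alcohol 7 (through 8), and the acetal O–CH2 bond of 7 to the phenol of 6. Each is a functional-group change on a small achiral compound. The demands are chemoselective alkylation of the phenol of 6 beside its primary alcohol, chlorination without free acid, and zinc insertion without homocoupling.

## Other disconnections considered

**Alternative 1:** The cut is at the two bonds between the benzylic carbons on ring A and C1'' of the middle rings, and the middle rings are taken back to cyclohexenones.
- *Forward key step:* both formyl groups of dialdehyde A1 would undergo aldol condensation with the kinetic lithium enolate of enone A2 (strong amide base, low temperature). Isomerisation of the cross-conjugated dienones (exocyclic alkene into the ring, then tautomerisation) would give the two phenols of A3.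
- *In favour:* the substituent at C4 of A2 must end up para to the new phenol oxygen, so C5'' regiochemistry is as certain as in the chosen plan (equal on this point). The terminal ring arrives already attached and no halide or transition metal is needed for the key bonds. No electrophilic substitution is run on an enantiopure flavanone in acid, which is better than step 1 of the chosen route.
- *Against:* a flavanone cannot be exposed to a lithium enolate without risk of opening ring C, so the heterocycle must be carried as the flavone. C2 then has to be created at the end by enantioselective conjugate reduction of a crowded, chelating flavone, for which no dependable general method exists; the chosen plan buys C2 and never touches it. The aldehydes of A1 are each flanked by two ortho substituents on a ring deactivated by the pyranone, so both the double formylation that makes A1 and the double aldol are uphill. A2 needs its own multi-step preparation.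
- *Comparison:* it trades a neutral cross-coupling for strong-base enolate chemistry plus an isomerisation. It is clearly longer: separate syntheses of A1 and A2, the condensation, an asymmetric reduction, and hydrogenolysis of three benzyl ethers, which endangers the benzylic C2–O1 bond once the flavanone exists.

**Alternative 2:** Ring A itself is dismantled: the C8–C8a and C6–C7 bonds are cut, leading back to cyclobutenone A4 and alkynyl ether A5, each carrying one complete arm.
- *Forward key step:* heating would open A4 to a vinylketene, which adds [2+2] to the electron-rich alkyne. Four-electron opening of the new cyclobutenone, six-electron closure of the dienylketene and tautomerisation would give phenol A6 with all substituents placed by the mechanism.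
- *In favour:* the benzannulation is regiospecific, so a pentasubstituted ring is assembled with no question of site selectivity. Because both arms are identical, later pyranone closure onto either ring oxygen gives the same constitution. Acid and Lewis acid are kept away from any stereocentre. On regiochemical certainty of ring A it equals the chosen plan, where C6 and C8 are simply the only free positions of 1.
- *Against:* ring A, with the right oxygenation and the C2 stereocentre, is available ready-made in 1. A4 and A5 each need a complete diarylmethane arm plus a sensitive function (a 3-alkoxycyclobutenone and a 1-methoxyalkyne, a labile class usually made and used without storage). After the annulation, C4a, flanked by two oxygen substituents, must still be acylated, ring C built, C2 set by an asymmetric oxa-Michael cyclisation, and five benzyl ethers removed by hydrogenolysis next to the benzylic C2–O1 bond.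
- *Comparison:* the pericyclic cascade is convergent, but it creates what can be bought. The route would run to well over twice the steps of the chosen one, with the stereocentre an open problem.

**Alternative 3:** The cut is at the two bonds between the distal benzylic carbons and the terminal rings, seen as an ortho-hydroxyalkylation in which the arm aldehydes of A7 are attacked by phenol A8.
- *Forward key step:* phenylboronic acid A9 would esterify A8 and hold the aryl aldehyde on boron. The phenol ortho carbon would attack the formyl carbon through a six-membered array, closing the two benzodioxaborin rings of A10, each with a new uncontrolled benzylic stereocentre. Reductive removal of both benzylic C–O bonds and deacetylation would then give 12.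
- *In favour:* ortho selectivity at the terminal ring is enforced by the boron tether. The terminal ring is the cheapest possible building block, needs no protecting group, and no organometallic reagent has to be made. The step count is shorter than the chosen route, which needs three steps to make 10: arming of 1 with aldehyde A11 in the manner of step 1, arm-selective acetylation to A7, the three-component reaction, reduction, deacetylation. On step economy and reagent cost it is the better plan.
- *Against:* the benzylic oxygen introduced in the key step must be taken out again. The ionic or catalytic hydrogenation that does so must tell the two dioxaborin C–O bonds from the C4 ketone and the benzylic C2–O1 bond, a selectivity the chosen plan never needs. The doubly benzylic, oxygen-activated carbinol carbon can ionise under hot acidic conditions and capture a second molecule of A8 to give a triarylmethane. The formyl group of A11 destabilises the quinone methide needed to attach the arms to 1, so A7 is harder to make than 5. A10 would be a diastereomer mixture until the reduction.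
- *Comparison:* both plans form the same bond set (the two distal diarylmethane links) late and in two directions. The chosen one is redox-neutral at carbon and fixes regiochemistry by a halogen; this one fixes it by a tether and pays with an extra reduction.

Key step: step 6

## Route

Step 1
Reactants: 1 (S)-pinostrobin [(2S)-5-hydroxy-7-methoxy-2-phenylchroman-4-one]; 2 5-bromo-2-hydroxybenzyl alcohol (2.6 equiv)
Product: 4 (S)-6,8-bis(5-bromo-2-hydroxybenzyl)-5-hydroxy-7-methoxyflavanone, via 4-bromo-6-methylidenecyclohexa-2,4-dien-1-one 3 (not isolated)
Conditions: ZnCl2 (anhydrous, 3 equiv), 1,4-dioxane, 90 °C, 2 added in portions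
Reagents that add atoms: none
Why: Lewis-acid Friedel–Crafts hydroxybenzylation, a known reaction of 2-hydroxybenzyl alcohols with 5,7-dioxygenated flavanones: ZnCl2 ionises 2 to the ortho-quinone methide 3, which is captured at C6 and C8, the only CH positions of ring A and each ortho or para to three oxygen substituents. The bromophenol rings of the product are much poorer nucleophiles, which limits over-alkylation; no stereocentre is formed and no bond to C2 is involved.

Step 2
Reactants: 4 (S)-6,8-bis(5-bromo-2-hydroxybenzyl)-5-hydroxy-7-methoxyflavanone
Product: 5 (S)-5-acetoxy-6,8-bis(2-acetoxy-5-bromobenzyl)-7-methoxyflavanone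
Conditions: Ac2O (6 equiv), pyridine, DMAP (10 mol %), CH2Cl2, 0 °C to rt
Reagents that add atoms: acetic anhydride, CC(=O)OC(C)=O
Why: DMAP-catalysed O-acylation (nucleophilic catalysis); the two arm phenols react first and the hydrogen-bonded, flanked 5-OH last. The weakly basic medium at or below room temperature should leave ring C closed, so C2 is retained, and all acidic protons are removed before the organozinc step.

Step 3
Reactants: 6 salicyl alcohol (2-hydroxybenzyl alcohol)
Product: 7 2-(methoxymethoxy)benzyl alcohol
Conditions: MOMCl (1.1 equiv), K2CO3, acetone, 0 °C to rt
Reagents that add atoms: chloromethyl methyl ether, COCCl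
Why: Williamson-type O-alkylation: K2CO3 deprotonates only the phenol, which is about five pKa units more acidic than the benzylic alcohol, and the phenoxide captures the alkoxymethyl chloride, so the primary alcohol stays free.

Step 4
Reactants: 7 2-(methoxymethoxy)benzyl alcohol
Product: 9 2-(methoxymethoxy)benzyl chloride, via 2-(methoxymethoxy)benzyl methanesulfonate 8 (not isolated)
Conditions: MsCl, Et3N, LiCl, THF, 0 °C to rt
Reagents that add atoms: methanesulfonyl chloride, CS(=O)(=O)Cl (mesyl group of 8); lithium chloride, [Li+].[Cl-] (chlorine of 9)
Why: Sulfonylation of the primary alcohol followed by SN2 displacement of the activated benzylic mesylate by chloride; amine base is present throughout, so no free HCl can attack the MOM acetal.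

Step 5
Reactants: 9 2-(methoxymethoxy)benzyl chloride
Product: 10 2-(methoxymethoxy)benzylzinc chloride (LiCl complex, titrated THF solution)
Conditions: Zn dust (activated with 1,2-dibromoethane and Me3SiCl), LiCl, THF, 25 °C
Reagents that add atoms: zinc, [Zn]
Why: LiCl-promoted direct insertion of zinc into the benzylic C–Cl bond; using the chloride and room temperature keeps Wurtz-type homocoupling low, and the acetal is inert to the organozinc.

Step 6
Reactants: 5 (S)-5-acetoxy-6,8-bis(2-acetoxy-5-bromobenzyl)-7-methoxyflavanone; 10 2-(methoxymethoxy)benzylzinc chloride (3 equiv)
Product: 11 (S)-5-acetoxy-6,8-bis{2-acetoxy-5-[2-(methoxymethoxy)benzyl]benzyl}-7-methoxyflavanone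
Conditions: Pd(OAc)2 (4 mol %), SPhos (2-dicyclohexylphosphino-2',6'-dimethoxybiphenyl, 8 mol %), THF, 25 to 40 °C, slow addition of 10
Reagents that add atoms: none
Why: Negishi cross-coupling of a benzylic zinc chloride with aryl bromides, an established reaction type that tolerates esters and ketones. Pd(OAc)2 is reduced by a little of 10 to a zerovalent palladium–SPhos species, which adds oxidatively into each C5''–Br bond to give an arylpalladium bromide of divalent palladium. Transmetalation from 10 and reductive elimination then form the C(sp2)–C(sp3) bond; the benzyl group has no β-hydrogen, so β-hydride elimination cannot intervene. No ring is closed and no stereocentre is created. The selectivity needed is for C–Br over the C4 ketone, the three aryl acetates and the two acetals, with retention at C2; it is secured by the low basicity and low carbonyl reactivity of the benzylzinc chloride and by the absence of added base. The site of each new bond is fixed by the bromine atoms para to the arm oxygens. The two reacting sites are remote from each other and from the crowded ring A, so both should couple under the same conditions, and slow addition of 10 limits its homocoupling.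

Step 7
Reactants: 11 (S)-5-acetoxy-6,8-bis{2-acetoxy-5-[2-(methoxymethoxy)benzyl]benzyl}-7-methoxyflavanone
Product: 12 5''-(2''''-hydroxybenzyl)uvarinol [(S)-5-hydroxy-6,8-bis[2-hydroxy-5-(2-hydroxybenzyl)benzyl]-7-methoxyflavanone]
Conditions: HCl (3 M in MeOH), MeOH–THF, 40 °C, under argon
Reagents that add atoms: none
Why: Acid-catalysed transesterification of the three aryl acetates and acetal exchange of the two MOM ethers with methanol in one operation. The C7 methyl ether, the four diarylmethane links and ring C are stable to dilute acid at this temperature, and no bond to C2 is broken, so the S configuration is carried through.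

## Compound list

1 | (S)-pinostrobin, (2S)-5-hydroxy-7-methoxy-2-phenylchroman-4-one | COc1cc(O)c2c(c1)O[C@H](c1ccccc1)CC2=O | starting material
2 | 5-bromo-2-hydroxybenzyl alcohol | OCc1cc(Br)ccc1O | starting material
3 | 4-bromo-6-methylidenecyclohexa-2,4-dien-1-one (ortho-quinone methide) | C=C1C=C(Br)C=CC1=O | intermediate
4 | (S)-6,8-bis(5-bromo-2-hydroxybenzyl)-5-hydroxy-7-methoxyflavanone | COc1c(Cc2cc(Br)ccc2O)c(O)c2c(c1Cc1cc(Br)ccc1O)O[C@H](c1ccccc1)CC2=O | intermediate
5 | (S)-5-acetoxy-6,8-bis(2-acetoxy-5-bromobenzyl)-7-methoxyflavanone | COc1c(Cc2cc(Br)ccc2OC(C)=O)c(OC(C)=O)c2c(c1Cc1cc(Br)ccc1OC(C)=O)O[C@H](c1ccccc1)CC2=O | intermediate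
6 | salicyl alcohol (2-hydroxybenzyl alcohol) | OCc1ccccc1O | starting material
7 | 2-(methoxymethoxy)benzyl alcohol | COCOc1ccccc1CO | intermediate
8 | 2-(methoxymethoxy)benzyl methanesulfonate | COCOc1ccccc1COS(C)(=O)=O | intermediate
9 | 2-(methoxymethoxy)benzyl chloride | COCOc1ccccc1CCl | intermediate
10 | 2-(methoxymethoxy)benzylzinc chloride | COCOc1ccccc1C[Zn]Cl | intermediate
11 | (S)-5-acetoxy-6,8-bis{2-acetoxy-5-[2-(methoxymethoxy)benzyl]benzyl}-7-methoxyflavanone | COc1c(Cc2cc(Cc3ccccc3OCOC)ccc2OC(C)=O)c(OC(C)=O)c2c(c1Cc1cc(Cc3ccccc3OCOC)ccc1OC(C)=O)O[C@H](c1ccccc1)CC2=O | intermediate
12 | 5''-(2''''-hydroxybenzyl)uvarinol, (S)-5-hydroxy-6,8-bis[2-hydroxy-5-(2-hydroxybenzyl)benzyl]-7-methoxyflavanone | COc1c(Cc2cc(Cc3ccccc3O)ccc2O)c(O)c2c(c1Cc1cc(Cc3ccccc3O)ccc1O)O[C@H](c1ccccc1)CC2=O | target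

## Step count and least certain steps

Total step count: 7. Longest linear sequence: 5 steps (steps 3, 4, 5, 6 and 7, from 6 to 12); from 1 the sequence is 4 steps (steps 1, 2, 6 and 7).

**Step 6 (key step).**
- *Most likely to go wrong:* stalling after the first coupling, with consumption of 10 by homocoupling and protonolysis and some reductive loss of bromine. The two aryl bromides carry para-acyloxy groups and are only moderately activated towards oxidative addition, and benzylic zinc reagents transmetalate twice on palladium easily. Erosion at C2 is not expected under neutral conditions but should be checked by chiral HPLC.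
- *Fallback (changes the order of bond formation):* the cross-coupling is moved to a small achiral bromide and the finished arms are attached to ring A last. Setting out from 2 and 10, coupling under the same Pd(OAc)2/SPhos conditions with slow addition of an excess of 10 (couplings of this type tolerate free hydroxyl groups) would give 2-(hydroxymethyl)-4-[2-(methoxymethoxy)benzyl]phenol F1. ZnCl2-mediated double hydroxybenzylation of 1 with F1, as in step 1, would give (S)-5-hydroxy-6,8-bis{2-hydroxy-5-[2-(methoxymethoxy)benzyl]benzyl}-7-methoxyflavanone F2. The conditions of step 7 would remove the two MOM groups (any already lost under the Lewis acid is of no consequence) and return to the route at 12.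

**Step 1.**
- *Most likely to go wrong:* incomplete second alkylation alongside further alkylation of the arm phenols and self-condensation of the benzylic alcohol, giving a statistical mixture. All partners are phenols and the electrophile is generated continuously. Prolonged heating with the Lewis acid could also erode C2 through reversible opening of ring C.
- *Fallback (cross-coupling in place of electrophilic substitution):* setting out from 1, dibromination with N-bromosuccinimide (MeCN, 0 °C) would give (S)-6,8-dibromo-5-hydroxy-7-methoxyflavanone F3. Double Negishi coupling with 10 (Pd(OAc)2, SPhos, THF; one further equivalent of 10 for the chelated phenol) would give (S)-5-hydroxy-7-methoxy-6,8-bis[2-(methoxymethoxy)benzyl]flavanone F4. Acid methanolysis would free (S)-5-hydroxy-6,8-bis(2-hydroxybenzyl)-7-methoxyflavanone F5. Para-selective bromination of the two arm phenols with tetrabutylammonium tribromide (CH2Cl2–MeOH, 0 °C; ring A has no free position) would return to the route at 4.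

**Step 2.**
- *Most likely to go wrong:* sluggish acylation of the hydrogen-bonded C5 hydroxyl, which sits between the carbonyl and the C6 arm. Forcing it with more base or heat invites base-induced opening and reclosure of ring C, with loss of configuration at C2.
- *Fallback (different protection pattern of the coupling precursor):* setting out from 4, acetylation without DMAP at 0 °C would be stopped at the arm phenols to give (S)-6,8-bis(2-acetoxy-5-bromobenzyl)-5-hydroxy-7-methoxyflavanone F6. The chelated 5-OH protonates benzylzinc reagents only slowly, so F6 would be coupled with 10 (one further equivalent) as in step 6 to (S)-6,8-bis{2-acetoxy-5-[2-(methoxymethoxy)benzyl]benzyl}-5-hydroxy-7-methoxyflavanone F7. Under the conditions of step 7 this returns to the route at 12.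

**Step 7.**
- *Most likely to go wrong:* methylene bridging or hydroxymethylation of the newly freed, electron-rich phenol rings by the formaldehyde equivalent released from the MOM groups. If the last acetate is slow and heating is prolonged, acid-promoted opening and reclosure of ring C would leave the constitution unchanged (the arms are identical) but erode C2.
- *Fallback (other protecting group on the terminal rings, two-stage unmasking):* setting out from 5, commercial 2-(benzyloxy)benzyl chloride F8 would be converted by Zn/LiCl insertion (as in step 5) into 2-(benzyloxy)benzylzinc chloride F9 and coupled as in step 6 to (S)-5-acetoxy-6,8-bis{2-acetoxy-5-[2-(benzyloxy)benzyl]benzyl}-7-methoxyflavanone F10. Brief methanolysis of the acetates with HCl in MeOH at room temperature (no formaldehyde source present) would give (S)-6,8-bis{5-[2-(benzyloxy)benzyl]-2-hydroxybenzyl}-5-hydroxy-7-methoxyflavanone F11. Hydrogenolysis (H2, 1 atm, Pd/C, EtOAc, stopped after uptake of two equivalents to spare the benzylic C2–O1 bond) would return to the route at 12.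

## Further compounds

F1 | step 6 | 2-(hydroxymethyl)-4-[2-(methoxymethoxy)benzyl]phenol | COCOc1ccccc1Cc1ccc(O)c(CO)c1
F2 | step 6 | (S)-5-hydroxy-6,8-bis{2-hydroxy-5-[2-(methoxymethoxy)benzyl]benzyl}-7-methoxyflavanone | COc1c(Cc2cc(Cc3ccccc3OCOC)ccc2O)c(O)c2c(c1Cc1cc(Cc3ccccc3OCOC)ccc1O)O[C@H](c1ccccc1)CC2=O
F3 | step 1 | (S)-6,8-dibromo-5-hydroxy-7-methoxyflavanone | COc1c(Br)c(O)c2c(c1Br)O[C@H](c1ccccc1)CC2=O
F4 | step 1 | (S)-5-hydroxy-7-methoxy-6,8-bis[2-(methoxymethoxy)benzyl]flavanone | COc1c(Cc2ccccc2OCOC)c(O)c2c(c1Cc1ccccc1OCOC)O[C@H](c1ccccc1)CC2=O
F5 | step 1 | (S)-5-hydroxy-6,8-bis(2-hydroxybenzyl)-7-methoxyflavanone | COc1c(Cc2ccccc2O)c(O)c2c(c1Cc1ccccc1O)O[C@H](c1ccccc1)CC2=O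
F6 | step 2 | (S)-6,8-bis(2-acetoxy-5-bromobenzyl)-5-hydroxy-7-methoxyflavanone | COc1c(Cc2cc(Br)ccc2OC(C)=O)c(O)c2c(c1Cc1cc(Br)ccc1OC(C)=O)O[C@H](c1ccccc1)CC2=O
F7 | step 2 | (S)-6,8-bis{2-acetoxy-5-[2-(methoxymethoxy)benzyl]benzyl}-5-hydroxy-7-methoxyflavanone | COc1c(Cc2cc(Cc3ccccc3OCOC)ccc2OC(C)=O)c(O)c2c(c1Cc1cc(Cc3ccccc3OCOC)ccc1OC(C)=O)O[C@H](c1ccccc1)CC2=O
F8 | step 7 | 2-(benzyloxy)benzyl chloride | ClCc1ccccc1OCc1ccccc1
F9 | step 7 | 2-(benzyloxy)benzylzinc chloride | Cl[Zn]Cc1ccccc1OCc1ccccc1
F10 | step 7 | (S)-5-acetoxy-6,8-bis{2-acetoxy-5-[2-(benzyloxy)benzyl]benzyl}-7-methoxyflavanone | COc1c(Cc2cc(Cc3ccccc3OCc3ccccc3)ccc2OC(C)=O)c(OC(C)=O)c2c(c1Cc1cc(Cc3ccccc3OCc3ccccc3)ccc1OC(C)=O)O[C@H](c1ccccc1)CC2=O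
F11 | step 7 | (S)-6,8-bis{5-[2-(benzyloxy)benzyl]-2-hydroxybenzyl}-5-hydroxy-7-methoxyflavanone | COc1c(Cc2cc(Cc3ccccc3OCc3ccccc3)ccc2O)c(O)c2c(c1Cc1cc(Cc3ccccc3OCc3ccccc3)ccc1O)O[C@H](c1ccccc1)CC2=O
A1 | alternative 1 | 5-(benzyloxy)-6,8-diformyl-7-methoxyflavone | COc1c(C=O)c(OCc2ccccc2)c2c(c1C=O)OC(c1ccccc1)=CC2=O
A2 | alternative 1 | 4-[2-(benzyloxy)benzyl]cyclohex-2-en-1-one (racemic) | O=C1C=CC(Cc2ccccc2OCc2ccccc2)CC1
A3 | alternative 1 | 5-(benzyloxy)-6,8-bis{5-[2-(benzyloxy)benzyl]-2-hydroxybenzyl}-7-methoxyflavone | COc1c(Cc2cc(Cc3ccccc3OCc3ccccc3)ccc2O)c(OCc2ccccc2)c2c(c1Cc1cc(Cc3ccccc3OCc3ccccc3)ccc1O)OC(c1ccccc1)=CC2=O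
A4 | alternative 2 | 3-(benzyloxy)-2-{2-(benzyloxy)-5-[2-(benzyloxy)benzyl]benzyl}cyclobut-2-en-1-one | O=C1CC(OCc2ccccc2)=C1Cc1cc(Cc2ccccc2OCc2ccccc2)ccc1OCc1ccccc1
A5 | alternative 2 | 1-(benzyloxy)-4-[2-(benzyloxy)benzyl]-2-(3-methoxyprop-2-yn-1-yl)benzene | COC#CCc1cc(Cc2ccccc2OCc2ccccc2)ccc1OCc1ccccc1
A6 | alternative 2 | 5-(benzyloxy)-3-methoxy-2,4-bis{2-(benzyloxy)-5-[2-(benzyloxy)benzyl]benzyl}phenol | COc1c(Cc2cc(Cc3ccccc3OCc3ccccc3)ccc2OCc2ccccc2)c(O)cc(OCc2ccccc2)c1Cc1cc(Cc2ccccc2OCc2ccccc2)ccc1OCc1ccccc1
A7 | alternative 3 | (S)-6,8-bis(2-acetoxy-5-formylbenzyl)-5-hydroxy-7-methoxyflavanone | COc1c(Cc2cc(C=O)ccc2OC(C)=O)c(O)c2c(c1Cc1cc(C=O)ccc1OC(C)=O)O[C@H](c1ccccc1)CC2=O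
A8 | alternative 3 | phenol | Oc1ccccc1
A9 | alternative 3 | phenylboronic acid | OB(O)c1ccccc1
A10 | alternative 3 | (S)-6,8-bis[2-acetoxy-5-(2-phenyl-4H-1,3,2-benzodioxaborin-4-yl)benzyl]-5-hydroxy-7-methoxyflavanone (dioxaborin C4 centres unassigned) | COc1c(Cc2cc(C3OB(c4ccccc4)Oc4ccccc34)ccc2OC(C)=O)c(O)c2c(c1Cc1cc(C3OB(c4ccccc4)Oc4ccccc34)ccc1OC(C)=O)O[C@H](c1ccccc1)CC2=O
A11 | alternative 3 | 4-hydroxy-3-(hydroxymethyl)benzaldehyde | O=Cc1ccc(O)c(CO)c1
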